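**Plan**

- Numbering: C1 is the enol acetate CH, C2 the other alkene CH, C3 the quaternary carbon carrying OAc and the formyl carbon C20, C4–C9 the chain (methyl on C7), and C10–C15 the ring (C10 stereocentre, C11=C12, gem-dimethyl C15).
- Retrosynthetic cuts, in order: the two acetates and the C1/C20 oxidation levels; C2–C3 (thioacetate aldol); C3–C4 (acylation of an oxalate); C5–C6 (oxirane opening); C7–CH3 (carbometalation of a C6≡C7 alkyne); last, the ring bond C10–C15.
- Forward order: the only ring is closed first from an acyclic C13 ketone. The chain then grows from C6 to C3/C20 in steps 2–5, one aldol adds C1–C2, and eight redox, protecting-group and acyl steps finish the molecule.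
- Enabling feature: ring C10–C15, with the C10 stereocentre, the C11=C12 alkene and the C15 gem-dimethyl group, is the 2,6,6-trimethylcyclohex-2-enyl end of a head-cyclised isoprenoid. The C10–C15 bond therefore maps onto a proton-triggered closure between the two alkenes of (E)-geranylacetone.
- Stereochemistry: C10 (S) from the fold imposed by the cyclase; (E)-C6=C7 from syn-carboalumination; C3 (R) from a copper–bis(oxazoline) aldol catalyst; (E)-C1=C2 from the steric bias of the quaternary C3 during enol acetylation.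

Key step: step 1

Remark: the single (E) isomer of geranylacetone is assumed as the commercial starting material (the ketone carbon becomes C7 and its methyl group becomes C6).
Remark: the face selectivity of the copper–bis(oxazoline) aldol is assigned by analogy with pyruvate esters, where the (S,S) ligand directs addition to the si face; the (R,R) ligand is therefore chosen for (R) at C3.

Step 1
Reactants: 1 (E)-geranylacetone
Product: 2 (S)-dihydro-α-ionone, 4-[(1S)-2,6,6-trimethylcyclohex-2-en-1-yl]butan-2-one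
Conditions: whole E. coli cells expressing an engineered squalene–hopene cyclase variant (Alicyclobacillus acidocaldarius enzyme, cavity reshaped for proton loss at C12), citrate buffer pH 6, cyclodextrin as solubiliser, 30 °C
Reagents that add atoms: none
Why: Proposed new method: the catalytic aspartic acid protonates C14 of the pre-folded diene, the tertiary C15 cation is captured by C10 of the C10=C11 alkene to form the C10–C15 bond, and an active-site base removes a C12 proton from the C11 cation to leave the C11=C12 alkene. The closest known reaction type is the monocyclisation of geranylacetone-type ketones by squalene–hopene cyclase variants, which ends at the exocyclic alkene or at a bicyclic enol ether. The six-membered ring C10–C15 closes in a chair-like 6-endo cation–olefin mode with respect to the C10=C11 alkene. The C10 stereocentre is controlled by the enzyme alone, whose cavity presents one face of C10=C11 to C15 in the fold that gives hopene-type ring A, which corresponds to (S). The step needs monocyclisation without capture of the C11 cation by the ketone oxygen, and proton loss from C12 rather than from the C11 methyl group or from C10. The substrate contributes only by having no third alkene, so these selectivities must come from a cavity that holds the ketone away from C11 and places the base over C12.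

Step 2
Reactants: 2 (S)-dihydro-α-ionone
Product: 4 (6S)-6-(but-3-yn-1-yl)-1,5,5-trimethylcyclohex-1-ene, via enol phosphate 3 (not isolated)
Conditions: LiN(iPr)2 (1.1 equiv), THF, −78 °C; ClP(O)(OEt)2, −78 °C to rt; then LiN(iPr)2 (2.3 equiv), −78 °C to rt; aq. NH4Cl
Reagents that add atoms: none
Why: This is the Negishi methyl ketone-to-alkyne sequence (kinetic deprotonation at the methyl group, O-phosphorylation, base-induced elimination of diethyl phosphate), and C10 is not acidic so it keeps its configuration.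

Step 3
Reactants: 4 (6S)-6-(but-3-yn-1-yl)-1,5,5-trimethylcyclohex-1-ene; 5 oxirane
Product: 8 (3E)-4-methyl-6-[(1S)-2,6,6-trimethylcyclohex-2-en-1-yl]hex-3-en-1-ol, via alkenylalane 6 (not isolated), via lithium alanate 7 (not isolated)
Conditions: AlMe3 (2 equiv), Cp2ZrCl2 (0.25 equiv), CH2Cl2, 0 °C to rt; volatiles removed; n-BuLi, hexane/THF, −78 to 0 °C; oxirane, 0 °C to rt; dilute aq. HCl work-up
Reagents that add atoms: trimethylaluminium C[Al](C)C
Why: Negishi zirconium-catalysed carboalumination adds methyl and aluminium syn across the terminal alkyne with methyl at the internal carbon, which fixes the (E) C6=C7 geometry, and the derived alanate opens oxirane with retention at the alkenyl carbon while the ring alkene stays inert.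

Step 4
Reactants: 8 (3E)-4-methyl-6-[(1S)-2,6,6-trimethylcyclohex-2-en-1-yl]hex-3-en-1-ol
Product: 9 (6S)-6-[(3E)-6-bromo-3-methylhex-3-en-1-yl]-1,5,5-trimethylcyclohex-1-ene
Conditions: CBr4, PPh3, CH2Cl2, 0 °C
Reagents that add atoms: carbon tetrabromide BrC(Br)(Br)Br
Why: The Appel reaction converts the primary alcohol to the bromide under neutral conditions that leave both alkenes and C10 untouched.

Step 5
Reactants: 9 (6S)-6-[(3E)-6-bromo-3-methylhex-3-en-1-yl]-1,5,5-trimethylcyclohex-1-ene; 10 diethyl oxalate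
Product: 12 ethyl (5E)-6-methyl-2-oxo-8-[(1S)-2,6,6-trimethylcyclohex-2-en-1-yl]oct-5-enoate, via Grignard reagent 11 (not isolated)
Conditions: Mg, THF, rt; then added to (CO2Et)2 (3 equiv), THF, −78 °C; aq. NH4Cl
Reagents that add atoms: none
Why: Grignard mono-addition to a dialkyl oxalate stops at the α-keto ester (C3 and C20) because the tetrahedral magnesium alkoxide is stable at −78 °C and the oxalate is in excess.

Step 6
Reactants: 13 S-tert-butyl thioacetate
Product: 14 1-(tert-butylsulfanyl)-1-(trimethylsilyloxy)ethene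
Conditions: LiN(iPr)2, THF, −78 °C; Me3SiCl, −78 °C to rt
Reagents that add atoms: chlorotrimethylsilane C[Si](C)(C)Cl
Why: O-Silylation of the lithium thioester enolate is the standard route to the silyl ketene thioacetal needed for a Mukaiyama aldol addition.

Step 7
Reactants: 12 ethyl (5E)-6-methyl-2-oxo-8-[(1S)-2,6,6-trimethylcyclohex-2-en-1-yl]oct-5-enoate; 14 1-(tert-butylsulfanyl)-1-(trimethylsilyloxy)ethene
Product: 16 ethyl (2R,5E)-2-[2-(tert-butylsulfanyl)-2-oxoethyl]-2-hydroxy-6-methyl-8-[(1S)-2,6,6-trimethylcyclohex-2-en-1-yl]oct-5-enoate, via trimethylsilyl ether 15 (not isolated)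
Conditions: Cu(OTf)2 (10 mol%), (R,R)-tBu-box ligand [2,2'-(propane-2,2-diyl)bis((4R)-4-tert-butyl-4,5-dihydrooxazole)] (11 mol%), THF, −78 °C; then 1 M HCl, THF, rt
Reagents that add atoms: none
Why: In this copper–bis(oxazoline)-catalysed Mukaiyama aldol addition the α-keto ester chelates divalent copper through both carbonyl oxygens in the ligand plane, one tert-butyl group blocks a ketone face, and with the (R,R) ligand the enol silane adds to the open re face to set C3 as (R) before acid removes the silyl group.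

Step 8
Reactants: 16 ethyl (2R,5E)-2-[2-(tert-butylsulfanyl)-2-oxoethyl]-2-hydroxy-6-methyl-8-[(1S)-2,6,6-trimethylcyclohex-2-en-1-yl]oct-5-enoate
Product: 17 (2R)-2-{(3E)-4-methyl-6-[(1S)-2,6,6-trimethylcyclohex-2-en-1-yl]hex-3-en-1-yl}butane-1,2,4-triol
Conditions: LiAlH4, THF, 0 °C to rt; Fieser work-up
Reagents that add atoms: none
Why: Hydride reduction takes both the thioester (C1) and the ester (C20) to primary alcohols, and C3 carries no hydrogen so it cannot epimerise.

Step 9
Reactants: 17 (2R)-2-{(3E)-4-methyl-6-[(1S)-2,6,6-trimethylcyclohex-2-en-1-yl]hex-3-en-1-yl}butane-1,2,4-triol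
Product: 18 2-[(4R)-2,2-dimethyl-4-{(3E)-4-methyl-6-[(1S)-2,6,6-trimethylcyclohex-2-en-1-yl]hex-3-en-1-yl}-1,3-dioxolan-4-yl]ethan-1-ol
Conditions: 2,2-dimethoxypropane, PPTS (cat.), acetone, rt
Reagents that add atoms: 2,2-dimethoxypropane COC(C)(C)OC
Why: Thermodynamic acetonide formation selects the five-membered 1,3-dioxolane on the C3/C20 diol, because the alternative 1,3-dioxane would place a C3 substituent axial and syn to an axial acetal methyl group, so only the C1 hydroxyl stays free.

Step 10
Reactants: 18 2-[(4R)-2,2-dimethyl-4-{(3E)-4-methyl-6-[(1S)-2,6,6-trimethylcyclohex-2-en-1-yl]hex-3-en-1-yl}-1,3-dioxolan-4-yl]ethan-1-ol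
Product: 19 2-[(4R)-2,2-dimethyl-4-{(3E)-4-methyl-6-[(1S)-2,6,6-trimethylcyclohex-2-en-1-yl]hex-3-en-1-yl}-1,3-dioxolan-4-yl]acetaldehyde
Conditions: Dess–Martin periodinane, pyridine, CH2Cl2, 0 °C to rt
Reagents that add atoms: none
Why: Dess–Martin oxidation of the primary alcohol stops at the C1 aldehyde under buffered, non-basic conditions that do not trigger β-elimination of the C3 oxygen.

Step 11
Reactants: 19 2-[(4R)-2,2-dimethyl-4-{(3E)-4-methyl-6-[(1S)-2,6,6-trimethylcyclohex-2-en-1-yl]hex-3-en-1-yl}-1,3-dioxolan-4-yl]acetaldehyde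
Product: 20 (E)-2-[(4R)-2,2-dimethyl-4-{(3E)-4-methyl-6-[(1S)-2,6,6-trimethylcyclohex-2-en-1-yl]hex-3-en-1-yl}-1,3-dioxolan-4-yl]ethenyl acetate
Conditions: Ac2O, Et3N, DMAP (cat.), CH2Cl2, rt to 40 °C
Reagents that add atoms: acetic anhydride CC(=O)OC(C)=O
Why: Enol acetate formation by O-acetylation of the aldehyde enolate should favour the (E) isomer because a cis arrangement of acetoxy and the quaternary C3 is strongly strained, and the ketal oxygen at C3 is a poor leaving group for the competing elimination.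

Step 12
Reactants: 20 (E)-2-[(4R)-2,2-dimethyl-4-{(3E)-4-methyl-6-[(1S)-2,6,6-trimethylcyclohex-2-en-1-yl]hex-3-en-1-yl}-1,3-dioxolan-4-yl]ethenyl acetate
Product: 21 (1E,3R,6E)-3-hydroxy-3-(hydroxymethyl)-7-methyl-9-[(1S)-2,6,6-trimethylcyclohex-2-en-1-yl]nona-1,6-dien-1-yl acetate
Conditions: AcOH/H2O 4:1, 40 °C
Reagents that add atoms: none
Why: Acid-catalysed acetal hydrolysis in aqueous acetic acid should spare the enol acetate, which needs mineral acid to hydrolyse, and should not ionise the C3–O bond, which is deactivated by the neighbouring C20 oxygen.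

Step 13
Reactants: 21 (1E,3R,6E)-3-hydroxy-3-(hydroxymethyl)-7-methyl-9-[(1S)-2,6,6-trimethylcyclohex-2-en-1-yl]nona-1,6-dien-1-yl acetate
Product: 23 (1E,3R,6E)-3-acetoxy-7-methyl-3-[(triethylsilyloxy)methyl]-9-[(1S)-2,6,6-trimethylcyclohex-2-en-1-yl]nona-1,6-dien-1-yl acetate, via triethylsilyl ether 22 (not isolated)
Conditions: Et3SiCl (1.1 equiv), Et3N, DMAP (cat.), CH2Cl2, −20 to 0 °C; then Ac2O, Et3N, DMAP (1 equiv), rt to 35 °C
Reagents that add atoms: chlorotriethylsilane CC[Si](Cl)(CC)CC; acetic anhydride CC(=O)OC(C)=O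
Why: Sterically selective silylation of the primary C20 hydroxyl is followed by Steglich-type DMAP-catalysed acetylation of the remaining tertiary C3 hydroxyl, and the (E) geometry prevents the enol acetate from transferring its acyl group intramolecularly.

Step 14
Reactants: 23 (1E,3R,6E)-3-acetoxy-7-methyl-3-[(triethylsilyloxy)methyl]-9-[(1S)-2,6,6-trimethylcyclohex-2-en-1-yl]nona-1,6-dien-1-yl acetate
Product: 24 (1E,3R,6E)-3-acetoxy-3-(hydroxymethyl)-7-methyl-9-[(1S)-2,6,6-trimethylcyclohex-2-en-1-yl]nona-1,6-dien-1-yl acetate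
Conditions: HF·pyridine, pyridine, THF, 0 °C
Reagents that add atoms: none
Why: Fluoride-mediated cleavage of the primary triethylsilyl ether under buffered, weakly acidic conditions generates no alkoxide, so migration of the tertiary acetate and cleavage of the enol acetate should not occur.

Step 15
Reactants: 24 (1E,3R,6E)-3-acetoxy-3-(hydroxymethyl)-7-methyl-9-[(1S)-2,6,6-trimethylcyclohex-2-en-1-yl]nona-1,6-dien-1-yl acetate
Product: 25 (1E,3R,6E)-3-acetoxy-3-formyl-7-methyl-9-[(1S)-2,6,6-trimethylcyclohex-2-en-1-yl]nona-1,6-dien-1-yl acetate (CNP0244145.1)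
Conditions: Dess–Martin periodinane, pyridine, CH2Cl2, 0 °C to rt
Reagents that add atoms: none
Why: Dess–Martin oxidation of the neopentyl-type primary alcohol gives the C20 aldehyde, which has no α-hydrogen and therefore cannot enolise, eliminate or epimerise.

**Compound list**

1 | (E)-geranylacetone, (5E)-6,10-dimethylundeca-5,9-dien-2-one | CC(C)=CCC/C(C)=C/CCC(C)=O | starting material
2 | (S)-dihydro-α-ionone, 4-[(1S)-2,6,6-trimethylcyclohex-2-en-1-yl]butan-2-one | CC(=O)CC[C@@H]1C(C)=CCCC1(C)C | intermediate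
3 | diethyl 4-[(1S)-2,6,6-trimethylcyclohex-2-en-1-yl]but-1-en-2-yl phosphate | C=C(CC[C@@H]1C(C)=CCCC1(C)C)OP(=O)(OCC)OCC | intermediate
4 | (6S)-6-(but-3-yn-1-yl)-1,5,5-trimethylcyclohex-1-ene | C#CCC[C@@H]1C(C)=CCCC1(C)C | intermediate
5 | oxirane | C1CO1 | starting material
6 | dimethyl{(1E)-2-methyl-4-[(1S)-2,6,6-trimethylcyclohex-2-en-1-yl]but-1-en-1-yl}alane | C[Al](C)/C=C(\C)CC[C@@H]1C(C)=CCCC1(C)C | intermediate
7 | lithium butyl(dimethyl){(1E)-2-methyl-4-[(1S)-2,6,6-trimethylcyclohex-2-en-1-yl]but-1-en-1-yl}alanate | [Li+].CCCC[Al-](C)(C)/C=C(\C)CC[C@@H]1C(C)=CCCC1(C)C | intermediate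
8 | (3E)-4-methyl-6-[(1S)-2,6,6-trimethylcyclohex-2-en-1-yl]hex-3-en-1-ol | OCC/C=C(\C)CC[C@@H]1C(C)=CCCC1(C)C | intermediate
9 | (6S)-6-[(3E)-6-bromo-3-methylhex-3-en-1-yl]-1,5,5-trimethylcyclohex-1-ene | BrCC/C=C(\C)CC[C@@H]1C(C)=CCCC1(C)C | intermediate
10 | diethyl oxalate | CCOC(=O)C(=O)OCC | starting material
11 | {(3E)-4-methyl-6-[(1S)-2,6,6-trimethylcyclohex-2-en-1-yl]hex-3-en-1-yl}magnesium bromide | Br[Mg]CC/C=C(\C)CC[C@@H]1C(C)=CCCC1(C)C | intermediate
12 | ethyl (5E)-6-methyl-2-oxo-8-[(1S)-2,6,6-trimethylcyclohex-2-en-1-yl]oct-5-enoate | CCOC(=O)C(=O)CC/C=C(\C)CC[C@@H]1C(C)=CCCC1(C)C | intermediate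
13 | S-tert-butyl thioacetate | CC(=O)SC(C)(C)C | starting material
14 | 1-(tert-butylsulfanyl)-1-(trimethylsilyloxy)ethene | C=C(O[Si](C)(C)C)SC(C)(C)C | intermediate
15 | ethyl (2R,5E)-2-[2-(tert-butylsulfanyl)-2-oxoethyl]-6-methyl-8-[(1S)-2,6,6-trimethylcyclohex-2-en-1-yl]-2-(trimethylsilyloxy)oct-5-enoate | CCOC(=O)[C@](CC(=O)SC(C)(C)C)(CC/C=C(\C)CC[C@@H]1C(C)=CCCC1(C)C)O[Si](C)(C)C | intermediate
16 | ethyl (2R,5E)-2-[2-(tert-butylsulfanyl)-2-oxoethyl]-2-hydroxy-6-methyl-8-[(1S)-2,6,6-trimethylcyclohex-2-en-1-yl]oct-5-enoate | CCOC(=O)[C@](CC(=O)SC(C)(C)C)(CC/C=C(\C)CC[C@@H]1C(C)=CCCC1(C)C)O | intermediate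
17 | (2R)-2-{(3E)-4-methyl-6-[(1S)-2,6,6-trimethylcyclohex-2-en-1-yl]hex-3-en-1-yl}butane-1,2,4-triol | OCC[C@@](CO)(CC/C=C(\C)CC[C@@H]1C(C)=CCCC1(C)C)O | intermediate
18 | 2-[(4R)-2,2-dimethyl-4-{(3E)-4-methyl-6-[(1S)-2,6,6-trimethylcyclohex-2-en-1-yl]hex-3-en-1-yl}-1,3-dioxolan-4-yl]ethan-1-ol | OCC[C@]1(CC/C=C(\C)CC[C@@H]2C(C)=CCCC2(C)C)COC(C)(C)O1 | intermediate
19 | 2-[(4R)-2,2-dimethyl-4-{(3E)-4-methyl-6-[(1S)-2,6,6-trimethylcyclohex-2-en-1-yl]hex-3-en-1-yl}-1,3-dioxolan-4-yl]acetaldehyde | O=CC[C@]1(CC/C=C(\C)CC[C@@H]2C(C)=CCCC2(C)C)COC(C)(C)O1 | intermediate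
20 | (E)-2-[(4R)-2,2-dimethyl-4-{(3E)-4-methyl-6-[(1S)-2,6,6-trimethylcyclohex-2-en-1-yl]hex-3-en-1-yl}-1,3-dioxolan-4-yl]ethenyl acetate | CC(=O)O/C=C/[C@]1(CC/C=C(\C)CC[C@@H]2C(C)=CCCC2(C)C)COC(C)(C)O1 | intermediate
21 | (1E,3R,6E)-3-hydroxy-3-(hydroxymethyl)-7-methyl-9-[(1S)-2,6,6-trimethylcyclohex-2-en-1-yl]nona-1,6-dien-1-yl acetate | CC(=O)O/C=C/[C@@](CO)(CC/C=C(\C)CC[C@@H]1C(C)=CCCC1(C)C)O | intermediate
22 | (1E,3R,6E)-3-hydroxy-7-methyl-3-[(triethylsilyloxy)methyl]-9-[(1S)-2,6,6-trimethylcyclohex-2-en-1-yl]nona-1,6-dien-1-yl acetate | CC(=O)O/C=C/[C@@](CO[Si](CC)(CC)CC)(CC/C=C(\C)CC[C@@H]1C(C)=CCCC1(C)C)O | intermediate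
23 | (1E,3R,6E)-3-acetoxy-7-methyl-3-[(triethylsilyloxy)methyl]-9-[(1S)-2,6,6-trimethylcyclohex-2-en-1-yl]nona-1,6-dien-1-yl acetate | CC(=O)O/C=C/[C@@](CO[Si](CC)(CC)CC)(CC/C=C(\C)CC[C@@H]1C(C)=CCCC1(C)C)OC(C)=O | intermediate
24 | (1E,3R,6E)-3-acetoxy-3-(hydroxymethyl)-7-methyl-9-[(1S)-2,6,6-trimethylcyclohex-2-en-1-yl]nona-1,6-dien-1-yl acetate | CC(=O)O/C=C/[C@@](CO)(CC/C=C(\C)CC[C@@H]1C(C)=CCCC1(C)C)OC(C)=O | intermediate
25 | (1E,3R,6E)-3-acetoxy-3-formyl-7-methyl-9-[(1S)-2,6,6-trimethylcyclohex-2-en-1-yl]nona-1,6-dien-1-yl acetate (CNP0244145.1) | CC(=O)O/C=C/[C@@](C=O)(CC/C=C(\C)CC[C@@H]1C(C)=CCCC1(C)C)OC(C)=O | target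

**Step count**

Total steps: 15. Longest linear sequence: 14 steps (steps 1–5 and 7–15, from (E)-geranylacetone); step 6 is a one-step side branch.

**Steps most likely to fail**

Step 1. The cation cascade may end by proton loss from the C11 methyl group (exocyclic alkene) or by capture of the C11 cation by the ketone oxygen instead of deprotonation at C12, or the variant may turn over poorly. The fallback sets out from 1 and uses a cyclase variant of the established kind that ends the cascade at the exocyclic alkene, which would give (S)-γ-dihydroionone F1 with the same C10 configuration. Brief treatment of F1 with catalytic TsOH in toluene at rt (or 85% H3PO4) would then protonate the methylene carbon and remove a C12 proton, moving the alkene to C11=C12 without touching C10. The isomerisation is stopped before deprotonation at C10 (the tetrasubstituted isomer) sets in, and the route is rejoined at 2.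

Step 11. The C1 enolate may expel the C3 ketal oxygen (E1cB, giving an enal) faster than it is O-acetylated, or the alkene geometry may not be fully controlled. The fallback sets out from alcohol 18 and avoids any enolate. Thioetherification with PhSSPh and PBu3 would give phenyl sulfide F2, and NaIO4 would oxidise it to sulfoxide F3. A Pummerer rearrangement (Ac2O, NaOAc, heat) would give α-acetoxy sulfide F4, and a second NaIO4 oxidation would give α-acetoxy sulfoxide F5. Warming F5 in toluene should bring about thermal syn-elimination of benzenesulfenic acid toward C2 and deliver the (E)-enol acetate, rejoining the route at 20.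

Step 14. The tertiary acetate may migrate to the freed primary C20 hydroxyl through a five-membered orthoester pathway during desilylation or before the oxidation. The fallback sets out from 23 and converts the primary triethylsilyl ether directly into the aldehyde by oxidative desilylation under Swern conditions ((COCl)2, DMSO, CH2Cl2, −78 to −30 °C, then Et3N). The silyl ether is turned into the alkoxysulfonium salt without a free hydroxyl persisting next to the acetate. This fallback makes no new compound (F0) and rejoins the route at 25.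

**Further compounds**

F1 | step 1 | (S)-γ-dihydroionone, 4-[(1S)-2,2-dimethyl-6-methylidenecyclohexyl]butan-2-one | CC(=O)CC[C@@H]1C(=C)CCCC1(C)C
F2 | step 11 | (4R)-2,2-dimethyl-4-{(3E)-4-methyl-6-[(1S)-2,6,6-trimethylcyclohex-2-en-1-yl]hex-3-en-1-yl}-4-[2-(phenylsulfanyl)ethyl]-1,3-dioxolane | c1ccccc1SCC[C@]1(CC/C=C(\C)CC[C@@H]2C(C)=CCCC2(C)C)COC(C)(C)O1
F3 | step 11 | (4R)-2,2-dimethyl-4-{(3E)-4-methyl-6-[(1S)-2,6,6-trimethylcyclohex-2-en-1-yl]hex-3-en-1-yl}-4-[2-(phenylsulfinyl)ethyl]-1,3-dioxolane (mixture at sulfur) | O=S(c1ccccc1)CC[C@]1(CC/C=C(\C)CC[C@@H]2C(C)=CCCC2(C)C)COC(C)(C)O1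
F4 | step 11 | 2-[(4R)-2,2-dimethyl-4-{(3E)-4-methyl-6-[(1S)-2,6,6-trimethylcyclohex-2-en-1-yl]hex-3-en-1-yl}-1,3-dioxolan-4-yl]-1-(phenylsulfanyl)ethyl acetate (mixture at C1) | CC(=O)OC(Sc1ccccc1)C[C@]1(CC/C=C(\C)CC[C@@H]2C(C)=CCCC2(C)C)COC(C)(C)O1
F5 | step 11 | 2-[(4R)-2,2-dimethyl-4-{(3E)-4-methyl-6-[(1S)-2,6,6-trimethylcyclohex-2-en-1-yl]hex-3-en-1-yl}-1,3-dioxolan-4-yl]-1-(phenylsulfinyl)ethyl acetate (mixture at C1 and sulfur) | CC(=O)OC(S(=O)c1ccccc1)C[C@]1(CC/C=C(\C)CC[C@@H]2C(C)=CCCC2(C)C)COC(C)(C)O1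
F0 | step 14 | none | none
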